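Locants follow the target SMILES as written: C1 (ring carbon bearing =CH2), C2 (OAc), C3, C4, C5 (Me), C6, C7 (OAc), C8, C9 (Me), C10, C11, C12, C13, C14 (Me), C15 (OH), C16 (OH).
Retrosynthetic cuts: the 15,16-diol goes back to a C15=C16 alkene. C6–C7 is cut, which contracts the eleven-membered ring to an eight-membered C7(=O)–O–C2 lactone. C9–C10 and C14–C15 are then cut together, with CO2 put back between C9 and C15. Last come the C7–O ester bond and C2–C3.
Enabling feature: in the six-membered ring (C8, C9, C10, C14, C15, C16) the C8=C9 alkene next to the diol is half of a cyclohexa-1,3-diene, cis-fused to the cyclopentane at C10–C14. C8 bears the acyl-level carbon C7 and C9 a methyl, and the C2 oxygen lies three atoms from C10 on the cyclopentane face that also carries C9 and C15. A 6-methyl-2-pyrone-5-carboxylate of the C2 alcohol therefore holds every ring atom plus one CO2.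
Forward order: the C3–C6 chain (plus one helper ester carbon) is joined to C2 by a zinc addition. The cyclopentene comes from ring contraction of the limonene cyclohexene. The six-membered ring and the temporary lactone come from a type 2 intramolecular pyrone Diels–Alder reaction with CO2 extrusion. The eleven-membered ring then comes from a three-atom ring expansion (O-to-C acyl shift), and the diol is installed last.
Stereochemistry: C11 comes from (R)-limonene and C5 from the (R)-glutarate half-ester. C2 is set by ligand-controlled dialkylzinc addition, C10 and C14 by the tethered suprafacial cycloaddition, and C7 by CBS reduction. C15 is set by convex-face dihydroxylation and C16 by hydroxyl-directed reduction.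

Key step: step 14

Assumption: compounds 1, 6, 7 and 11 are taken as commercial. β denotes the face of the six-membered ring that carries H10 and the C14 methyl group, and α the opposite face.

Step 1
Reactants: 1 methyl hydrogen (R)-3-methylglutarate
Product: 3 (S)-4-methyltetrahydro-2H-pyran-2-one, via hydroxy acid 2 (not isolated)
Conditions: NaH (1.0 equiv), THF, 0 °C; LiBH4, 50 °C; then 3 M HCl, rt
Reagents that add atoms: none
Why: Chemoselective LiBH4 reduction of an ester beside a carboxylate salt, followed by acid lactonisation, leaves the stereocentre untouched, and reducing the ester end (not the acid end) gives the lactone whose methyl-bearing carbon has the C5 configuration of the target.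

Step 2
Reactants: 3 (S)-4-methyltetrahydro-2H-pyran-2-one
Product: 5 methyl (R)-5-iodo-3-methylpentanoate, via silyl ester 4 (not isolated)
Conditions: Me3SiI, CH2Cl2, rt; then MeOH, rt
Reagents that add atoms: iodotrimethylsilane, C[Si](C)(C)I; methanol, CO
Why: Lactone opening by Me3SiI (SN2 of iodide at the activated O–CH2 carbon) followed by acid-catalysed methanolysis of the silyl ester gives the iodo ester without touching C5.

Step 3
Reactants: 6 tert-butyl acetoacetate; 7 methyl propiolate
Product: 9 tert-butyl 6-methyl-2-oxo-2H-pyran-5-carboxylate, via Michael adduct 8 (not isolated)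
Conditions: DBU (0.2 equiv), toluene, rt then 110 °C
Reagents that add atoms: none
Why: Base-catalysed Michael addition of the β-keto ester to the ynoate and lactonisation of the Z-enol form is the classical α-pyrone synthesis, and only the ketone oxygen can close onto the methyl ester, so the methyl group ends at pyrone C6 and the tert-butyl ester at pyrone C5.

Step 4
Reactants: 9 tert-butyl 6-methyl-2-oxo-2H-pyran-5-carboxylate
Product: 10 6-methyl-2-oxo-2H-pyran-5-carboxylic acid
Conditions: CF3CO2H/CH2Cl2 (1:1), rt
Reagents that add atoms: none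
Why: Acidolysis of the tert-butyl ester (E1 loss of isobutene) uses conditions to which the acid-stable, base-sensitive pyrone is inert.

Step 5
Reactants: 11 (R)-(+)-limonene
Product: 14 (R)-2-(4-methylcyclohex-3-en-1-yl)prop-2-en-1-ol, via allyllithium 12 (not isolated), via allylboronate 13 (not isolated)
Conditions: n-BuLi, TMEDA, rt; B(OMe)3, THF, −78 °C; H2O2, aq NaOH, 0 °C
Reagents that add atoms: hydrogen peroxide, OO
Why: Allylic metalation of limonene by n-BuLi·TMEDA takes place at the isopropenyl methyl group, and borylation/oxidation of this allyl anion (both termini CH2, so no regiochemical issue) gives the primary allylic alcohol with the future C11 centre untouched.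

Step 6
Reactants: 14 (R)-2-(4-methylcyclohex-3-en-1-yl)prop-2-en-1-ol
Product: 15 (R)-2-(4-methylcyclohex-3-en-1-yl)acrylaldehyde
Conditions: MnO2, CH2Cl2, rt
Reagents that add atoms: none
Why: Allylic alcohol oxidation with MnO2 stops at the α-substituted acrolein and leaves the isolated ring alkene alone.

Step 7
Reactants: 5 methyl (R)-5-iodo-3-methylpentanoate; 15 (R)-2-(4-methylcyclohex-3-en-1-yl)acrylaldehyde
Product: 17 methyl (3S,6R)-6-hydroxy-3-methyl-7-[(R)-4-methylcyclohex-3-en-1-yl]oct-7-enoate, via dialkylzinc 16 (not isolated)
Conditions: 5, Et2Zn, CuI (cat.), neat, 50 °C, then vacuum; Ti(OiPr)4, (1S,2S)-1,2-bis(trifluoromethanesulfonamido)cyclohexane (8 mol %), 15, toluene, −20 °C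
Reagents that add atoms: none
Why: Iodine–zinc exchange gives the ester-tolerant dialkylzinc, and the titanium bis(sulfonamide)-catalysed enantioselective dialkylzinc addition, which is at its best with α-branched enals, should set C2 as (R) under control of the (1S,2S) ligand (the mirror image of the ligand that gives (S)-1-phenylpropanol from benzaldehyde and Et2Zn), irrespective of the remote centres.

Step 8
Reactants: 17 methyl (3S,6R)-6-hydroxy-3-methyl-7-[(R)-4-methylcyclohex-3-en-1-yl]oct-7-enoate
Product: 18 tert-butyldimethylsilyl ether of 17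
Conditions: TBSCl, imidazole, DMF, rt
Reagents that add atoms: tert-butyldimethylsilyl chloride, CC(C)(C)[Si](C)(C)Cl
Why: Standard silylation masks the C2 alcohol, which would otherwise form a lactol with the aldehyde of step 9 and be isomerised by rhodium in step 11.

Step 9
Reactants: 18 tert-butyldimethylsilyl ether of 17
Product: 20 methyl (3S,6R,8R)-6-(tert-butyldimethylsilyloxy)-3-methyl-7-methylidene-11-oxo-8-(2-oxoethyl)dodecanoate, via ozonide 19 (not isolated)
Conditions: O3 (1.0 equiv, Sudan Red 7B end point), CH2Cl2, −78 °C; Me2S, −78 °C to rt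
Reagents that add atoms: ozone, [O-][O+]=O
Why: Chemoselective ozonolysis should take the electron-rich trisubstituted ring alkene, because the 1,1-disubstituted alkene is deactivated and shielded by the allylic silyl ether, and reductive work-up gives the keto aldehyde.

Step 10
Reactants: 20 methyl (3S,6R,8R)-6-(tert-butyldimethylsilyloxy)-3-methyl-7-methylidene-11-oxo-8-(2-oxoethyl)dodecanoate
Product: 21 methyl (3S,6R)-6-(tert-butyldimethylsilyloxy)-7-[(1S)-2-formyl-3-methylcyclopent-2-en-1-yl]-3-methyloct-7-enoate
Conditions: piperidine (0.3 equiv), AcOH (0.3 equiv), toluene, 80 °C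
Reagents that add atoms: none
Why: Enamine-mediated intramolecular aldol condensation (5-enolexo closure of the aldehyde α-carbon C10 onto the methyl ketone C14) is the known ring contraction of limonene-type keto aldehydes and should not epimerise C11, whose descriptor changes only because of the formyl group.

Step 11
Reactants: 21 methyl (3S,6R)-6-(tert-butyldimethylsilyloxy)-7-[(1S)-2-formyl-3-methylcyclopent-2-en-1-yl]-3-methyloct-7-enoate
Product: 22 methyl (3S,6R)-6-(tert-butyldimethylsilyloxy)-3-methyl-7-[(1R)-3-methylcyclopent-2-en-1-yl]oct-7-enoate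
Conditions: [Rh(cod)Cl]2 (3 mol %), dppp (12 mol %), diglyme, 160 °C, argon sweep
Reagents that add atoms: none
Why: Tsuji–Wilkinson decarbonylation (insertion into the formyl C–H bond, CO extrusion, reductive elimination with retention at the alkenyl carbon) removes the helper formyl group and leaves the trisubstituted C10=C14 alkene.

Step 12
Reactants: 22 methyl (3S,6R)-6-(tert-butyldimethylsilyloxy)-3-methyl-7-[(1R)-3-methylcyclopent-2-en-1-yl]oct-7-enoate
Product: 23 methyl (3S,6R)-6-hydroxy-3-methyl-7-[(1R)-3-methylcyclopent-2-en-1-yl]oct-7-enoate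
Conditions: HF·pyridine, THF, 0 °C to rt
Reagents that add atoms: none
Why: Fluoride-mediated desilylation under mildly acidic conditions frees the C2 alcohol and spares the methyl ester and the skipped diene.

Step 13
Reactants: 10 6-methyl-2-oxo-2H-pyran-5-carboxylic acid; 23 methyl (3S,6R)-6-hydroxy-3-methyl-7-[(1R)-3-methylcyclopent-2-en-1-yl]oct-7-enoate
Product: 25 6-methyl-2-oxo-2H-pyran-5-carboxylate ester of alcohol 23, via acid chloride 24 (not isolated)
Conditions: 10, (COCl)2, DMF (cat.), CH2Cl2, 0 °C to rt, concentrate; 23, pyridine, CH2Cl2, 0 °C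
Reagents that add atoms: none
Why: Acylation of the secondary allylic alcohol by the acid chloride occurs at oxygen with retention at C2 and installs a tether whose atoms all stay in the target as C7 and the C2 oxygen.

Step 14
Reactants: 25 6-methyl-2-oxo-2H-pyran-5-carboxylate ester of alcohol 23
Product: 27 tricyclic dienyl lactone (eight-membered C7(=O)-O-C2 lactone; C8=C9 and C15=C16 diene; cis C10/C14 fusion), via bridged lactone 26 (not isolated)
Conditions: o-dichlorobenzene (0.005 M), BHT (10 mol %), sealed tube, 160 °C then 200 °C
Reagents that add atoms: none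
Why: The electron-poor 2-pyrone (diene C9=C8–C16=C15, activated by the C7 ester) adds suprafacially to the electron-rich trisubstituted C10=C14 alkene in an inverse-electron-demand type 2 intramolecular Diels–Alder reaction, and the 2-oxabicyclo[2.2.2]octenone 26 then loses CO2 by retro-[4+2], which makes the sequence irreversible and leaves the C8=C9/C15=C16 diene; the closest known reaction types are the thermal cycloaddition/decarboxylation of coumalate esters with unactivated alkenes and type 2 intramolecular Diels–Alder closures of bicyclo[5.3.1] frameworks. The six-membered ring closes by the [4+2] event itself (bonds C9–C10 and C14–C15), and the temporary eight-membered lactone (C7, O, C2, C1, C11, C10, C9, C8) closes as the 1,3-bridge of the type 2 mode, with the tether forced endo under C8 and the O–C(=O) bridge on the β face. C10 and C14 arise cis because addition to the ring alkene is suprafacial, and their sense relative to C11 is fixed by the five-atom tether C7–O–C2–C1–C11, which can reach only the cyclopentene face that carries C1, so that C1, C9 and C15 end up cis on the five-membered ring as in the target (a long all-carbon tether would be free to deliver the diene to the opposite face). Regiochemistry is matched three times: the nucleophilic CH terminus C10 meets the electrophilic pyrone C6 position (C9), the alternative would join the two methyl-bearing carbons C9 and C14, and it would need a 1,4-bridge. Chemoselectivity over the C1=CH2 alkene is secured because that alkene lies inside the tether, only three atoms from C8, where cycloaddition would give an unattainably strained bridgehead alkene. The strain of the E-configured C8=C9 bond within the eight-membered lactone is accepted on purpose, since it drives step 15.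

Step 15
Reactants: 27 tricyclic dienyl lactone
Product: 28 eleven-membered β-keto ester (C7 ketone; CO2Me on C6; free C2 alcohol)
Conditions: LiN(SiMe3)2 (2.3 equiv), THF (0.01 M), −78 to 0 °C; AcOH quench
Reagents that add atoms: none
Why: Proposed new method: kinetic deprotonation of the only enolisable ester (at C6; the lactone carbonyl C7 has no α-hydrogen) gives an enolate that reaches C7 through a seven-membered cyclic transition state (C6, C5, C4, C3, C2, O, C7), the tetrahedral adduct collapses by expelling the C2 alkoxide with the C2–O bond and its configuration intact, and the O-to-C acyl shift is pulled forward by release of the strain of the E-alkene in the eight-membered lactone and by deprotonation of the β-keto ester by the second equivalent of base, so that the eight-membered ring grows by three atoms into the eleven-membered carbocycle; the closest known reaction types are the Dieckmann condensation and the base-induced O-to-C acyl migrations of the Baker–Venkataraman and Chan type, which have not been used over this distance or to expand a lactone.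

Step 16
Reactants: 28 eleven-membered β-keto ester
Product: 29 tricyclic hydroxy dienone (C2 alcohol; C7 ketone)
Conditions: LiCl, H2O, DMSO, 140 °C
Reagents that add atoms: none
Why: Krapcho dealkoxycarbonylation (chloride SN2 at the ester methyl group, then loss of CO2 from the β-keto carboxylate) removes the helper ester under neutral conditions, and the reverse acyl shift is barred by the strain of the eight-membered lactone.

Step 17
Reactants: 29 tricyclic hydroxy dienone
Product: 30 tricyclic (2R,7S)-dienediol
Conditions: (R)-2-methyl-CBS-oxazaborolidine (0.5 equiv), catecholborane (3 equiv), toluene, −78 to −40 °C; aqueous work-up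
Reagents that add atoms: none
Why: In this Corey–Bakshi–Shibata reduction the fully substituted alkenyl carbon C8 is the large group and C6H2 the small one, so the (R)-oxazaborolidine should give the (S)-carbinol at C7 (the sense in which it gives (S)-1-phenylethanol from acetophenone), and catecholborane at low temperature does not hydroborate the alkenes.

Step 18
Reactants: 30 tricyclic (2R,7S)-dienediol
Product: 31 tricyclic 2,7-diacetoxy diene
Conditions: Ac2O, DMAP (cat.), pyridine, CH2Cl2, rt
Reagents that add atoms: acetic anhydride, CC(=O)OC(C)=O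
Why: DMAP-catalysed acetylation of both secondary alcohols puts the two acetates in place before the diol oxygens exist, so four hydroxyl groups never have to be told apart.

Step 19
Reactants: 31 tricyclic 2,7-diacetoxy diene
Product: 32 (15R,16S)-15β,16β-cis-diol diacetate
Conditions: OsO4 (5 mol %), NMO, acetone/H2O, 0 °C
Reagents that add atoms: N-methylmorpholine N-oxide, C[N+]1([O-])CCOCC1; water, O
Why: In this Upjohn dihydroxylation OsO4 ignores the tetrasubstituted C8=C9 bond, should prefer the conjugated cis-disubstituted C15=C16 bond to the C1=CH2 alkene (deactivated by the allylic acetate and buried on the concave side), and should add from the convex β face because the α face is roofed by C1 and C2 of the eleven-membered ring, which sets C15 as (R).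

Step 20
Reactants: 32 (15R,16S)-15β,16β-cis-diol diacetate
Product: 33 (15R)-15β-hydroxy-16-ketone diacetate
Conditions: IBX (1.1 equiv), DMSO, rt
Reagents that add atoms: none
Why: IBX oxidises 1,2-diols to α-ketols without C–C cleavage and should take the allylic, less hindered C16 carbinol rather than the neopentyl C15 carbinol.

Step 21
Reactants: 33 (15R)-15β-hydroxy-16-ketone diacetate
Product: 34 target CNP0286573.1
Conditions: Me4NBH(OAc)3, MeCN/AcOH, −30 °C
Reagents that add atoms: none
Why: In this hydroxyl-directed triacetoxyborohydride reduction (Evans–Saksena type) boron binds the C15 β-hydroxyl and hands hydride to the β face of the C16 ketone, which is also the open convex face, giving the 16α (R) alcohol trans to C15–OH, while acetates and alkenes are inert to the reagent.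

Compound list
1 | methyl hydrogen (R)-3-methylglutarate | COC(=O)C[C@H](C)CC(O)=O | starting material
2 | (S)-5-hydroxy-3-methylpentanoic acid | OCC[C@H](C)CC(O)=O | intermediate
3 | (S)-4-methyltetrahydro-2H-pyran-2-one | C[C@H]1CCOC(=O)C1 | intermediate
4 | trimethylsilyl (R)-5-iodo-3-methylpentanoate | ICC[C@H](C)CC(=O)O[Si](C)(C)C | intermediate
5 | methyl (R)-5-iodo-3-methylpentanoate | ICC[C@H](C)CC(=O)OC | intermediate
6 | tert-butyl acetoacetate | CC(=O)CC(=O)OC(C)(C)C | starting material
7 | methyl propiolate | C#CC(=O)OC | starting material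
8 | 1-tert-butyl 5-methyl (Z)-2-acetylpent-3-enedioate (configurationally labile at C2) | COC(=O)/C=C\C(C(C)=O)C(=O)OC(C)(C)C | intermediate
9 | tert-butyl 6-methyl-2-oxo-2H-pyran-5-carboxylate | CC1=C(C(=O)OC(C)(C)C)C=CC(=O)O1 | intermediate
10 | 6-methyl-2-oxo-2H-pyran-5-carboxylic acid | CC1=C(C(O)=O)C=CC(=O)O1 | intermediate
11 | (R)-(+)-limonene | CC1=CC[C@@H](CC1)C(C)=C | starting material
12 | (R)-2-(4-methylcyclohex-3-en-1-yl)allyllithium | CC1=CC[C@@H](CC1)C(=C)C[Li] | intermediate
13 | dimethyl (R)-[2-(4-methylcyclohex-3-en-1-yl)allyl]boronate | CC1=CC[C@@H](CC1)C(=C)CB(OC)OC | intermediate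
14 | (R)-2-(4-methylcyclohex-3-en-1-yl)prop-2-en-1-ol | CC1=CC[C@@H](CC1)C(=C)CO | intermediate
15 | (R)-2-(4-methylcyclohex-3-en-1-yl)acrylaldehyde | CC1=CC[C@@H](CC1)C(=C)C=O | intermediate
16 | bis[(R)-5-methoxy-3-methyl-5-oxopentyl]zinc | COC(=O)C[C@@H](C)CC[Zn]CC[C@H](C)CC(=O)OC | intermediate
17 | methyl (3S,6R)-6-hydroxy-3-methyl-7-[(R)-4-methylcyclohex-3-en-1-yl]oct-7-enoate | CC1=CC[C@@H](CC1)C(=C)[C@H](O)CC[C@H](C)CC(=O)OC | intermediate
18 | tert-butyldimethylsilyl ether of 17 | CC1=CC[C@@H](CC1)C(=C)[C@H](O[Si](C)(C)C(C)(C)C)CC[C@H](C)CC(=O)OC | intermediate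
19 | secondary ozonide of the ring alkene of 18 (both trioxolane diastereomers) | CC12OOC(O1)C[C@@H](CC2)C(=C)[C@H](O[Si](C)(C)C(C)(C)C)CC[C@H](C)CC(=O)OC | intermediate
20 | methyl (3S,6R,8R)-6-(tert-butyldimethylsilyloxy)-3-methyl-7-methylidene-11-oxo-8-(2-oxoethyl)dodecanoate | O=CC[C@@H](CCC(C)=O)C(=C)[C@H](O[Si](C)(C)C(C)(C)C)CC[C@H](C)CC(=O)OC | intermediate
21 | methyl (3S,6R)-6-(tert-butyldimethylsilyloxy)-7-[(1S)-2-formyl-3-methylcyclopent-2-en-1-yl]-3-methyloct-7-enoate | CC1=C(C=O)[C@@H](CC1)C(=C)[C@H](O[Si](C)(C)C(C)(C)C)CC[C@H](C)CC(=O)OC | intermediate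
22 | methyl (3S,6R)-6-(tert-butyldimethylsilyloxy)-3-methyl-7-[(1R)-3-methylcyclopent-2-en-1-yl]oct-7-enoate | CC1=C[C@@H](CC1)C(=C)[C@H](O[Si](C)(C)C(C)(C)C)CC[C@H](C)CC(=O)OC | intermediate
23 | methyl (3S,6R)-6-hydroxy-3-methyl-7-[(1R)-3-methylcyclopent-2-en-1-yl]oct-7-enoate | CC1=C[C@@H](CC1)C(=C)[C@H](O)CC[C@H](C)CC(=O)OC | intermediate
24 | 6-methyl-2-oxo-2H-pyran-5-carbonyl chloride | CC1=C(C(Cl)=O)C=CC(=O)O1 | intermediate
25 | 6-methyl-2-oxo-2H-pyran-5-carboxylate ester of alcohol 23 (C2 R, C5 S, C11 R) | CC1=C[C@@H](CC1)C(=C)[C@H](OC(=O)C2=C(C)OC(=O)C=C2)CC[C@H](C)CC(=O)OC | intermediate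
26 | 2-oxabicyclo[2.2.2]oct-5-en-3-one cycloadduct (C9–C10 and C14–C15 formed, O–C(=O) bridge from C9 to C15 on the β face, C8=C16 alkene, eight-membered lactone C7(=O)–O–C2) | C=C1[C@@H](CC[C@H](C)CC(=O)OC)OC(=O)C2=C[C@@H]5C(=O)O[C@@]2(C)[C@@H]3[C@H]1CC[C@@]35C | intermediate
27 | tricyclic dienyl lactone (eight-membered C7(=O)–O–C2 lactone, C8=C9 and C15=C16 diene, cis C10/C14 fusion, C1, C9 and C15 cis on the cyclopentane, C3–C6 chain with methyl ester on C2) | C=C1[C@@H](CC[C@H](C)CC(=O)OC)OC(=O)C2=C(C)[C@@H]3[C@H]1CC[C@]3(C)C=C2 | intermediate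
28 | eleven-membered β-keto ester (C7 ketone, CO2Me on C6 as epimer/enol mixture, free (2R)-alcohol, C8=C9/C15=C16 diene) | C=C1[C@H](O)CC[C@H](C)C(C(=O)OC)C(=O)C2=C(C)[C@@H]3[C@H]1CC[C@]3(C)C=C2 | intermediate
29 | tricyclic hydroxy dienone ((2R)-alcohol, C7 ketone) | C=C1[C@H](O)CC[C@H](C)CC(=O)C2=C(C)[C@@H]3[C@H]1CC[C@]3(C)C=C2 | intermediate
30 | tricyclic (2R,7S)-dienediol | C=C1[C@H](O)CC[C@H](C)C[C@H](O)C2=C(C)[C@@H]3[C@H]1CC[C@]3(C)C=C2 | intermediate
31 | tricyclic (2R,7S)-2,7-diacetoxy diene | C=C1[C@H](OC(C)=O)CC[C@H](C)C[C@H](OC(C)=O)C2=C(C)[C@@H]3[C@H]1CC[C@]3(C)C=C2 | intermediate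
32 | (15R,16S)-15β,16β-cis-diol diacetate | C=C1[C@H](OC(C)=O)CC[C@H](C)C[C@H](OC(C)=O)C2=C(C)[C@@H]3[C@H]1CC[C@]3(C)[C@@H](O)[C@H]2O | intermediate
33 | (15R)-15β-hydroxy-16-ketone diacetate | C=C1[C@H](OC(C)=O)CC[C@H](C)C[C@H](OC(C)=O)C2=C(C)[C@@H]3[C@H]1CC[C@]3(C)[C@@H](O)C2=O | intermediate
34 | CNP0286573.1 (2R,5S,7S,10S,11R,14S,15R,16R) | C=C1[C@H](OC(C)=O)CC[C@H](C)C[C@H](OC(C)=O)C2=C(C)[C@@H]3[C@H]1CC[C@]3(C)[C@@H](O)[C@@H]2O | target

Total step count: 21. Longest linear sequence: 17 steps (steps 5–21 from 11, and equally steps 1, 2 and 7–21 from 1).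

Steps most likely to fail

Step 15. The acyl shift may not start, because the seven-membered transition state is slow and γ-deprotonation at the C9 methyl group competes. It may also stall at the tetrahedral adduct.
The fallback uses known reactions, sets out from 27 and returns at 28. Methanolysis (K2CO3, MeOH) should open the strained lactone to the hydroxy diester F1. Silylation (TBSOTf, 2,6-lutidine) gives the silyl ether diester F2. A high-dilution crossed Dieckmann condensation (TiCl4, Bu3N, CH2Cl2) is possible in one direction only, since the C7 dienoate cannot enolise, and closes the eleven-membered ring to the silylated β-keto ester F3. HF·pyridine then gives 28.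

Step 14. The cycloaddition may be too slow to outrun thermal decomposition, because the ester tether must adopt its s-cis form and twist out of conjugation. Alternatively, the bridged lactone may resist loss of CO2 because the product holds a strained E-alkene.
The fallback changes the diene and the extruded fragment, sets out from 23 and returns at 27. Commercial 2-methylthiophene-3-carboxylic acid is oxidised before any alkene is present (H2O2, (CF3CO)2O) to 2-methylthiophene-3-carboxylic acid 1,1-dioxide F4. This acid is esterified with 23 (EDC, DMAP cat.) to the thiophene dioxide ester F5. Thiophene dioxides are more reactive inverse-demand dienes than pyrones, and on mild heating in dilute toluene F5 should give the sulfone-bridged cycloadduct F6. This adduct sheds SO2 cheletropically far more easily than a pyrone adduct sheds CO2 and delivers 27.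

Step 19. Facial selectivity may be poor or reversed, with attack anti to the axial C14 methyl group.
The fallback inverts the other carbinol, sets out from 31 and returns at 34. Addition from the α face gives the 15α,16α-cis-diol F7, in which C16 is already correct. Selective silylation of the less hindered allylic hydroxyl (TESCl, imidazole) gives the 16-O-triethylsilyl ether F8. Dess–Martin oxidation gives the 15-ketone F9. NaBH4 (MeOH, −40 °C) should then deliver hydride from the same accessible α face to give the 15β-alcohol F10, and HF·pyridine gives 34.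

Further compounds
F1 | step 15 | hydroxy diester (C7 methyl dienoate, free C2 alcohol, chain methyl ester) | COC(=O)C1=C(C)[C@@H]2[C@@H](CC[C@]2(C)C=C1)C(=C)[C@H](O)CC[C@H](C)CC(=O)OC
F2 | step 15 | silyl ether diester (TBS ether of F1) | COC(=O)C1=C(C)[C@@H]2[C@@H](CC[C@]2(C)C=C1)C(=C)[C@H](O[Si](C)(C)C(C)(C)C)CC[C@H](C)CC(=O)OC
F3 | step 15 | silylated β-keto ester (TBS ether of 28) | C=C1[C@H](O[Si](C)(C)C(C)(C)C)CC[C@H](C)C(C(=O)OC)C(=O)C2=C(C)[C@@H]3[C@H]1CC[C@]3(C)C=C2
F4 | step 14 | 2-methylthiophene-3-carboxylic acid 1,1-dioxide | CC1=C(C(O)=O)C=CS1(=O)=O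
F5 | step 14 | thiophene dioxide ester of alcohol 23 | CC1=C[C@@H](CC1)C(=C)[C@H](OC(=O)C2=C(C)S(=O)(=O)C=C2)CC[C@H](C)CC(=O)OC
F6 | step 14 | sulfone-bridged cycloadduct (SO2 bridge from C9 to C15 on the β face) | C=C1[C@@H](CC[C@H](C)CC(=O)OC)OC(=O)C2=C[C@@H]5S(=O)(=O)[C@@]2(C)[C@@H]3[C@H]1CC[C@@]35C
F7 | step 19 | 15α,16α-cis-diol diacetate | C=C1[C@H](OC(C)=O)CC[C@H](C)C[C@H](OC(C)=O)C2=C(C)[C@@H]3[C@H]1CC[C@]3(C)[C@H](O)[C@@H]2O
F8 | step 19 | 16-O-triethylsilyl ether of F7 | C=C1[C@H](OC(C)=O)CC[C@H](C)C[C@H](OC(C)=O)C2=C(C)[C@@H]3[C@H]1CC[C@]3(C)[C@H](O)[C@@H]2O[Si](CC)(CC)CC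
F9 | step 19 | 15-ketone 16-O-triethylsilyl ether | C=C1[C@H](OC(C)=O)CC[C@H](C)C[C@H](OC(C)=O)C2=C(C)[C@@H]3[C@H]1CC[C@]3(C)C(=O)[C@@H]2O[Si](CC)(CC)CC
F10 | step 19 | 15β-alcohol 16-O-triethylsilyl ether | C=C1[C@H](OC(C)=O)CC[C@H](C)C[C@H](OC(C)=O)C2=C(C)[C@@H]3[C@H]1CC[C@]3(C)[C@@H](O)[C@@H]2O[Si](CC)(CC)CC
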